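**Retrosynthetic overview**
1. Target ⇒ open O1–C2: a p-quinone methide that already carries the C3 stereocentre. The dihydrofuran ring is the only ring made and closes last, by trans-selective oxa-1,6-addition of the ring A 4-OH.
2. p-Quinone methide ⇒ cut C3–C3a: piceatannol o-quinone (electrophilic at C8) plus unprotected oxyresveratrol (nucleophilic at C5 of ring A), joined by an enantioselective vinylogous Friedel–Crafts addition under a chiral phosphoric acid.
3. Piceatannol o-quinone ⇐ piceatannol (Ag2O). Piceatannol and oxyresveratrol are both purchased natural stilbenes, so the oxidative heterodimerisation is a single operation.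

Whichever enantiomer of the acid delivers the (2S,3S) series is taken; the facial sense of this new step must be confirmed on the first run (chiral HPLC, ECD), and both enantiomers of the acid are equally available.

**Step 1**
Reactants: 1 piceatannol; 2 oxyresveratrol
Product: 5 (2S,3S)-2-(3,4-dihydroxyphenyl)-3-(3,5-dihydroxyphenyl)-5-[(E)-2-(3,5-dihydroxyphenyl)ethenyl]-2,3-dihydro-1-benzofuran-6-ol (target; 2,3-trans), via piceatannol o-quinone 3 (not isolated), via p-quinone methide 4 (not isolated)
Conditions: 1 added over 10 min to Ag2O (3 equiv), Na2SO4, EtOAc, −30 °C, then cold filtration (Celite, Ar); filtrate added over 1 h to 2 (2.5 equiv), 3,3′-bis(2,4,6-triisopropylphenyl)-1,1′-binaphthalene-2,2′-diyl hydrogen phosphate (10 mol%, the enantiomer that gives the (2S,3S) product), 4 Å MS, EtOAc, −40 → −20 °C, dark, 12 h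
Reagents that add atoms: none
Why: Proposed new method: Ag2O oxidises only the catechol of 1 to the o-quinone 3 (classical catechol-to-o-quinone oxidation), in which C8 is the terminus of the vinylogous acceptor O=C3–C2=C1–C7=C8; 3,3′-bis(2,4,6-triisopropylphenyl)-1,1′-binaphthalene-2,2′-diyl hydrogen phosphate is expected to hold 3 through its P–OH (quinone carbonyls) and 2 through its P=O (4-OH of ring A), so that C5 of ring A (ortho to that OH, para to the 2-OH, unhindered) adds to one enantiotopic face of C8 in an enantio-determining vinylogous 1,6-Friedel–Crafts (Michael) addition that sets C3 as S, after which the p-quinone methide 4 is closed by the same phenol oxygen in a 5-exo oxa-1,6-addition (overall a biomimetic oxidative formal [3+2] phenol–stilbene coupling, C8–C5′ then O–C7 as in the presumed biosynthesis) with the catechol ring going anti to the C3 aryl group (C2 = S, trans; the closure is reversible under the acid, so trans is also the equilibrium outcome); the closest known reaction types are chiral phosphoric acid-catalysed 1,6- and 1,8-additions of phenols, naphthols and indoles to p-quinone methides, acid-catalysed formal [3+2] annulations of quinones, and the racemic silver-mediated 8–5′ oxidative dimerisation of resveratrol to δ-viniferin.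

**Compound list**
1 | piceatannol, (E)-4-[2-(3,5-dihydroxyphenyl)ethenyl]benzene-1,2-diol | Oc1ccc(/C=C/c2cc(O)cc(O)c2)cc1O | starting material
2 | oxyresveratrol, (E)-4-[2-(3,5-dihydroxyphenyl)ethenyl]benzene-1,3-diol | Oc1ccc(/C=C/c2cc(O)cc(O)c2)c(O)c1 | starting material
3 | piceatannol o-quinone, 4-[(E)-2-(3,5-dihydroxyphenyl)ethenyl]cyclohexa-3,5-diene-1,2-dione | O=C1C=CC(/C=C/c2cc(O)cc(O)c2)=CC1=O | intermediate
4 | p-quinone methide, 4-{(2S)-2-(3,5-dihydroxyphenyl)-2-[2,4-dihydroxy-5-((E)-3,5-dihydroxystyryl)phenyl]ethylidene}-2-hydroxycyclohexa-2,5-dien-1-one (geometry of the exocyclic quinone methide alkene not fixed) | O=C1C=CC(=C[C@@H](c2cc(O)cc(O)c2)c2cc(/C=C/c3cc(O)cc(O)c3)c(O)cc2O)C=C1O | intermediate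
5 | (2S,3S)-2-(3,4-dihydroxyphenyl)-3-(3,5-dihydroxyphenyl)-5-[(E)-2-(3,5-dihydroxyphenyl)ethenyl]-2,3-dihydro-1-benzofuran-6-ol (CNP0263230.1) | Oc1cc(O)cc(/C=C/c2cc3c(cc2O)O[C@H](c2ccc(O)c(O)c2)[C@H]3c2cc(O)cc(O)c2)c1 | target

**Totals**
Total step count: 1. Longest linear sequence: 1 (1 + 2 → 5).

**Steps most likely to fail**
The route has a single step, so only that step is ranked and there is no second or third.

Step 1. The o-quinone 3 can also react as a heterodiene across the alkene of 2 (benzodioxanes), be attacked at its ring carbons or by ring B of 2, or condense with its own resorcinol ring. The enantioselectivity of the new step is also unproven. If the ee is below 99%, one pass of chiral HPLC polishes the product. The fallback sets out from 1 and 2 and comes back at 5. Both stilbenes are oxidised together with AgOAc (2 equiv, MeOH, 50 °C, dark), the conditions that dimerise resveratrol in the 8–5′ sense. The C8–C5′ bond is then made by free phenoxyl radical coupling and the quinone methide closes trans, but without stereocontrol. The product is the racemate, that is 5 together with its (2R,3R)-enantiomer F1. Homodimers and regioisomers are removed on C18 silica, and 5 is separated from F1 by preparative HPLC on an amylose tris(3,5-dimethylphenylcarbamate) phase.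

**Further compounds**
F1 | step 1 | (2R,3R)-2-(3,4-dihydroxyphenyl)-3-(3,5-dihydroxyphenyl)-5-[(E)-2-(3,5-dihydroxyphenyl)ethenyl]-2,3-dihydro-1-benzofuran-6-ol (enantiomer of 5) | Oc1cc(O)cc(/C=C/c2cc3c(cc2O)O[C@@H](c2ccc(O)c(O)c2)[C@@H]3c2cc(O)cc(O)c2)c1
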